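The readings come from a simulation with constants of no real substance; noise was put on by code.

- A small charge came first: the oak run set 0.40 M of starting material against 0.80 M of protic impurity. The cedar run raised the charge to 0.60 M at the same impurity.

| setting | oak | cedar | flask |
|---|---|---|---|
| starting material | 0.40 M | 0.60 M | 0.80 M |
| protic impurity | 0.80 M | 0.80 M | 0.800 M |
| remark | run made earlier | run made earlier |  |
| time |  |  | 4.0 d |

| run | time / d | target / % | starting material / % |
|---|---|---|---|
| oak | 0.0556 | 21.8 | 36.2 |
| oak | 0.104 | 28.3 | 21.3 |
| oak | 0.167 | 32.1 | 12.8 |
| oak | 0.333 | 28.6 | 6.9 |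
| oak | 0.625 | 20.5 | 4.5 |
| oak | 1.25 | 12.4 | 3.3 |
| oak | 2.50 | 4.3 | 1.0 |
| cedar | 0.0556 | 22.0 | 36.5 |
| cedar | 0.104 | 29.0 | 22.5 |
| cedar | 0.167 | 31.6 | 13.3 |
| cedar | 0.333 | 30.0 | 8.1 |
| cedar | 0.625 | 22.8 | 6.4 |
| cedar | 1.25 | 14.2 | 3.2 |
| cedar | 2.50 | 6.8 | 2.1 |

(scatter of a reading: 0.5 percentage points)

- the earlier runs were read with a standard deviation of 0.5 percentage points

- the best time, 4.0 d at the latest, for target
- the amount of target, in percent of the starting material charged, at that time
- the first time at which target reaches 17%, in the same percent

- I compared the early readings. At 0.0556 d, starting material read 36.2% in oak and 36.5% in cedar.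
- The peak readings of target stood at 0.167 d in both runs: 32.1% in oak and 31.6% in cedar.
- The tails parted. At 2.50 d, cedar read more target than oak, 6.8% against 4.3%.
- So I asked what end state each flask approached. I assumed that in the end each unit of starting material charged took up one protic impurity.
- The next flask had 1.00 as its impurity ratio, which I defined as c(protic impurity) over c(starting material) at the charge.
- With a ratio above one, starting material is the limiting reagent. Under my assumption, at a ratio of one or above, the share of impurity left at the end is one minus the inverse ratio. That gave 50.0% for oak, 25.0% for cedar and 0% for the next flask.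
- I expected that flask to have a slower tail. But target fell after its peak reading in both runs, so I decided to keep the recipe and stop near the peak, not at 4.0 d.
- The forecast gave 0.2 d, 32.5% and 0.88 h, and held that “the early peak barely changes”.
- The flask gave 0.205 d, 33.1% and 0.831 h.

    starting material ⇌ isomer of the product B (K = 0.220, k = 0.00790 /min)
    starting material ⇌ target (K = 2.75, k = 0.00528 /min)
    starting material ⇌ isomer of the product A (K = 0.750, k = 0.00101 /min)
    starting material + protic impurity → quenched substrate (k = 0.00823 /M/min)

- In the flask, the half-life of starting material by quenching alone began at 0.073 d, below the 0.091 d of the forward step to target, but at 0.194 d it stood at 0.13 d. The ratio 1.00 promised the flask 0% spare impurity, and 1.26% remained at 40.0 d; the neighbour flask with 1.4 M of impurity, ratio 1.75 equiv, was reckoned at 42.9% left, held 43% at 4.00 d, and reached a best target of 24.8%.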